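## Retrosynthetic overview

1. The three esters go on last, one oxidation level at a time: target ⇐ diol 18 (double acetylation) ⇐ ketone 16 (bulky hydride, axial OH) ⇐ hydroxy ketone 14 (angeloylation of its only free OH).
2. 14 ⇐ bridged acylal 12 by methanolysis. The 7-oxabicyclo[2.2.1]heptane oxygen bridge is a temporary ring, absent from the target. It fixes the configuration of the angelate carbinol carbon, differentiates the two ring oxygens (carbinol versus masked ketone) and strains the ring alkene so that diimide reduces it alone, from the exo face.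
3. 12 ⇐ 11 ⇐ Diels–Alder reaction of the 2-acetoxy-4-alkylfuran 9 with methacrolein (a propene equivalent whose formyl group is removed later). It forms ring bonds C1–C6 and C4–C5 of the target (furan C5–CH2 and furan C2–C(CH3)) and the only carbocycle. The enabling feature is the furan ring of 9 (O1, C2–C5): an s-cis-locked, electron-rich diene whose termini C5 and C2 already carry both ring oxygens, with the 2-acetoxy and 4-alkyl groups both making C5 the nucleophilic end.
4. 9 ⇐ 3-alkylfuran 6 (C–H borylation at C5, oxidation, enol acetylation) ⇐ furan-3-carbaldehyde 1 + mesityl oxide 2; the two side-chain stereocentres come from a copper-catalysed conjugate methylation and a CBS reduction.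
5. Ring order: furan (purchased) → cyclohexene ring closed in the cycloaddition (oxanorbornene) → oxygen bridge opened to leave the cyclohexane.

Key step: step 8

Remark (structure read from the SMILES): ring C1 (angelate) R, C2 (side chain) S, C4 (acetate) R, C5 (methyl) S; side chain C2' R, C4' R; the unsaturated ester is the (Z)-2-methylbut-2-enoate (angelate). The two ring oxygens and the ring methyl are cis to each other, the side chain is trans to them.

Remark (sense of induction): in steps 2, 3 and 8 the catalyst antipode named is the one expected by analogy to give the drawn isomer; its mirror image would be used if a first experiment showed the opposite sense.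

Abbreviation: "TBS side chain" = (2R,4R)-4-[(tert-butyldimethylsilyl)oxy]-6-methylhept-5-en-2-yl.

## Route

Step 1
Reactants: 1 furan-3-carbaldehyde; 2 mesityl oxide (4-methylpent-3-en-2-one)
Product: 3 (1E)-1-(furan-3-yl)-5-methylhexa-1,4-dien-3-one
Conditions: NaOH (aq., cat.), EtOH, 0 °C → rt
Reagents that add atoms: none
Why: Claisen–Schmidt (crossed aldol) condensation of the methyl-ketone terminus of 2 with the non-enolisable aldehyde, followed by E1cB dehydration, should give the conjugated E-alkene.

Step 2
Reactants: 3 dienone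
Product: 4 (6R)-6-(furan-3-yl)-2-methylhept-2-en-4-one
Conditions: MeMgBr, CuBr·SMe2 (5 mol%), (S)-1-[(R)-2-(diphenylphosphino)ferrocenyl]ethyldicyclohexylphosphine (6 mol%), t-BuOMe, −75 °C; aq. NH4Cl
Reagents that add atoms: methylmagnesium bromide, C[Mg]Br
Why: Copper-catalysed asymmetric conjugate addition of a Grignard reagent to an acyclic enone; only the furyl-bearing β-monosubstituted alkene should react (the β,β-dimethyl end is too hindered), and the chiral ferrocenyl diphosphine selects the alkene face, setting the side-chain methyl stereocentre.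

Step 3
Reactants: 4 furyl enone
Product: 5 (4R,6R)-6-(furan-3-yl)-2-methylhept-2-en-4-ol
Conditions: (S)-1-methyl-3,3-diphenyltetrahydro-1H,3H-pyrrolo[1,2-c][1,3,2]oxazaborole ((S)-Me-CBS, 20 mol%), catecholborane, toluene, −78 °C; MeOH, aq. NaHCO3
Reagents that add atoms: none
Why: Corey–Bakshi–Shibata 1,2-reduction of an enone; the alkenyl group acts as the large substituent, so the (S)-catalyst should give the (R)-allylic alcohol under reagent control, the existing stereocentre being remote.

Step 4
Reactants: 5 allylic alcohol
Product: 6 TBS ether of 5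
Conditions: TBSCl, imidazole, DMF, rt
Reagents that add atoms: tert-butyldimethylsilyl chloride, CC(C)(C)[Si](C)(C)Cl
Why: Standard silylation; the silyl ether keeps this oxygen distinct from the ring hydroxyl that is angeloylated in step 11 and survives every later basic, hydridic and Lewis-acidic step.

Step 5
Reactants: 6 3-alkylfuran
Product: 7 furan-2-yl pinacol boronate (boron on C5 of the original furan, i.e. 2-boryl-4-alkylfuran)
Conditions: [Ir(OMe)(cod)]2 (1.5 mol%; cod = 1,5-cyclooctadiene), 4,4'-di-tert-butyl-2,2'-bipyridine (3 mol%), B2pin2 (1.0 equiv), hexane, rt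
Reagents that add atoms: bis(pinacolato)diboron, CC1(C)OB(OC1(C)C)B1OC(C)(C)C(C)(C)O1
Why: Iridium-catalysed heteroarene C–H borylation is sterically controlled and goes to an α-position; of the two α C–H bonds only the one remote from the branched side chain is accessible.

Step 6
Reactants: 7 furyl boronate
Product: 8 4-(TBS side chain)furan-2(5H)-one (β-substituted butenolide)
Conditions: 30% aq. H2O2, NaHCO3, THF, 0 °C → rt
Reagents that add atoms: hydrogen peroxide, OO
Why: Oxidation of the C–B bond (1,2-migration from boron to oxygen) gives the 2-oxygenated furan, obtained as its lactone tautomer; buffered peroxide should leave the trisubstituted alkene and the silyl ether alone.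

Step 7
Reactants: 8 butenolide
Product: 9 4-(TBS side chain)furan-2-yl acetate
Conditions: Ac2O, Et3N, 4-(dimethylamino)pyridine (cat.), CH2Cl2, 0 °C
Reagents that add atoms: acetic anhydride, CC(=O)OC(C)=O
Why: γ-Deprotonation of the butenolide gives the aromatic furan-2-olate, which is O-acetylated (enol ester formation) to an isolable 2-acetoxyfuran, the diene of the key step.

Step 8
Reactants: 9 2-acetoxy-4-alkylfuran; 10 methacrolein (2-methylprop-2-enal)
Product: 11 (1S,2R,4R)-2-formyl-2-methyl-5-(TBS side chain)-7-oxabicyclo[2.2.1]hept-5-en-1-yl acetate (formyl exo)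
Conditions: (S)-1-(2-methylphenyl)-3,3-diphenyltetrahydro-1H,3H-pyrrolo[1,2-c][1,3,2]oxazaborole (20 mol%) activated with HN(SO2CF3)2 (18 mol%), 10 (5 equiv), CH2Cl2, −78 → −40 °C; Et3N quench at −78 °C
Reagents that add atoms: none
Why: The protonated oxazaborolidine binds methacrolein s-trans and the furan adds across its C5 and C2 in a concerted, asynchronous [4+2] cycloaddition (C5–CH2 bond leading); the closest precedents are oxazaborolidinium-catalysed Diels–Alder reactions of furans and of 1-acyloxydienes with α-substituted acroleins. The cyclohexene ring closes in this intermolecular suprafacial–suprafacial [4+2] mode, and the furan ring survives as the 7-oxa bridge. Bicycle C1 and C4 are held cis by the bridging oxygen, C2 is set by the exo-formyl preference of α-substituted acroleins, and the absolute sense by the catalyst, which shields one face of the enal. Regioselectivity is needed and is secured because the 2-acetoxy and the 4-alkyl group both make C5 the nucleophilic terminus, so CH2 bonds to C5 and the methyl-bearing carbon to C2. High exo selectivity is also needed, because it links the furan face (the C4 configuration, the only one kept to the end) to the catalyst-controlled enal face; the remote side-chain stereocentres should not override the catalyst. The adduct is kept cold and reduced at once, since furan adducts can revert.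

Step 9
Reactants: 11 oxanorbornene adduct
Product: 12 (1S,2R,4R,5S)-2-formyl-2-methyl-5-(TBS side chain)-7-oxabicyclo[2.2.1]heptan-1-yl acetate (side chain endo)
Conditions: KO2CN=NCO2K (excess), AcOH, 1,4-dioxane, 10–20 °C, crude 11 used directly
Reagents that add atoms: none
Why: Diimide reduction (concerted syn transfer of H2) should be far faster at the strained oxanorbornene alkene than at the unstrained trisubstituted side-chain alkene; delivery from the exo face (the endo face is blocked by the C2 methyl) puts the side chain endo, trans to the bridging oxygen, which sets target C2 and also stops cycloreversion.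

Step 10
Reactants: 12 bridged acylal
Product: 14 (2S,4R,5S)-4-hydroxy-2-methyl-5-(TBS side chain)cyclohexan-1-one, via keto aldehyde 13 (not isolated)
Conditions: K2CO3 (0.3 equiv), MeOH, 0 °C → rt
Reagents that add atoms: none
Why: Methanolysis of the bridgehead (acylal-type) acetate unmasks the ketone and opens the oxygen bridge with retention at the carbinol carbon; the non-enolisable α-formyl ketone 13 then loses its formyl group by retro-Claisen cleavage, and the now enolisable α-centre equilibrates to the all-equatorial isomer with methyl cis to the hydroxyl (thermodynamic control, sets target C5).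

Step 11
Reactants: 14 hydroxy ketone; 15 angelic acid ((2Z)-2-methylbut-2-enoic acid)
Product: 16 (1R,2S,5S)-5-methyl-4-oxo-2-(TBS side chain)cyclohexyl (2Z)-2-methylbut-2-enoate
Conditions: 15, 2,4,6-Cl3C6H2COCl, Et3N, toluene, rt; then 14, 80 °C (no nucleophilic pyridine catalyst)
Reagents that add atoms: none
Why: Yamaguchi esterification through the mixed anhydride; 14 has a single hydroxyl, and leaving out the nucleophilic catalyst should keep the Z-alkene from isomerising to the tiglate.

Step 12
Reactants: 16 angelate ketone
Product: 17 (1R,2S,4R,5S)-4-hydroxy-5-methyl-2-(TBS side chain)cyclohexyl (2Z)-2-methylbut-2-enoate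
Conditions: Li[HB(s-Bu)3] (1.1 equiv), THF, −78 °C; aq. NH4Cl
Reagents that add atoms: none
Why: Substrate-controlled ketone reduction; the bulky trialkylborohydride attacks the conformationally fixed 2-methylcyclohexanone along the equatorial trajectory and should give the axial alcohol cis to the adjacent equatorial methyl (sets target C4), while the hindered angelate is not touched at −78 °C.

Step 13
Reactants: 17 silyl ether
Product: 18 (1R,2S,4R,5S)-4-hydroxy-2-[(2R,4R)-4-hydroxy-6-methylhept-5-en-2-yl]-5-methylcyclohexyl (2Z)-2-methylbut-2-enoate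
Conditions: HF·pyridine, pyridine, THF, 0 °C → rt
Reagents that add atoms: none
Why: Fluoride-mediated silyl ether cleavage under pyridine-buffered conditions, which should spare the angelate and not ionise the allylic alcohol.

Step 14
Reactants: 18 diol
Product: 19 target, (1R,2S,4R,5S)-4-acetoxy-2-[(2R,4R)-4-acetoxy-6-methylhept-5-en-2-yl]-5-methylcyclohexyl (2Z)-2-methylbut-2-enoate
Conditions: Ac2O, pyridine, 4-(dimethylamino)pyridine (cat.), CH2Cl2, rt
Reagents that add atoms: acetic anhydride, CC(=O)OC(C)=O
Why: Acyl-transfer-catalysed acetylation of both remaining hydroxyls (axial ring OH and allylic OH) in one operation; no stereocentre is affected.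

## Compound list

1 | furan-3-carbaldehyde | O=Cc1ccoc1 | starting material
2 | 4-methylpent-3-en-2-one (mesityl oxide) | CC(=O)C=C(C)C | starting material
3 | (1E)-1-(furan-3-yl)-5-methylhexa-1,4-dien-3-one | CC(C)=CC(=O)/C=C/c1ccoc1 | intermediate
4 | (6R)-6-(furan-3-yl)-2-methylhept-2-en-4-one | C[C@H](CC(=O)C=C(C)C)c1ccoc1 | intermediate
5 | (4R,6R)-6-(furan-3-yl)-2-methylhept-2-en-4-ol | C[C@H](C[C@@H](O)C=C(C)C)c1ccoc1 | intermediate
6 | tert-butyl{[(4R,6R)-6-(furan-3-yl)-2-methylhept-2-en-4-yl]oxy}dimethylsilane | C[C@H](C[C@@H](O[Si](C)(C)C(C)(C)C)C=C(C)C)c1ccoc1 | intermediate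
7 | 2-{4-[(2R,4R)-4-{[tert-butyl(dimethyl)silyl]oxy}-6-methylhept-5-en-2-yl]furan-2-yl}-4,4,5,5-tetramethyl-1,3,2-dioxaborolane | C[C@H](C[C@@H](O[Si](C)(C)C(C)(C)C)C=C(C)C)c1coc(B2OC(C)(C)C(C)(C)O2)c1 | intermediate
8 | 4-[(2R,4R)-4-{[tert-butyl(dimethyl)silyl]oxy}-6-methylhept-5-en-2-yl]furan-2(5H)-one | C[C@H](C[C@@H](O[Si](C)(C)C(C)(C)C)C=C(C)C)C1=CC(=O)OC1 | intermediate
9 | 4-[(2R,4R)-4-{[tert-butyl(dimethyl)silyl]oxy}-6-methylhept-5-en-2-yl]furan-2-yl acetate | C[C@H](C[C@@H](O[Si](C)(C)C(C)(C)C)C=C(C)C)c1coc(OC(C)=O)c1 | intermediate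
10 | 2-methylprop-2-enal (methacrolein) | CC(=C)C=O | starting material
11 | (1S,2R,4R)-5-[(2R,4R)-4-{[tert-butyl(dimethyl)silyl]oxy}-6-methylhept-5-en-2-yl]-2-formyl-2-methyl-7-oxabicyclo[2.2.1]hept-5-en-1-yl acetate (exo-formyl) | O1[C@@H]2C[C@](C)(C=O)[C@@]1(OC(C)=O)C=C2[C@H](C)C[C@@H](O[Si](C)(C)C(C)(C)C)C=C(C)C | intermediate
12 | (1S,2R,4R,5S)-5-[(2R,4R)-4-{[tert-butyl(dimethyl)silyl]oxy}-6-methylhept-5-en-2-yl]-2-formyl-2-methyl-7-oxabicyclo[2.2.1]heptan-1-yl acetate (side chain endo) | O1[C@@H]2C[C@](C)(C=O)[C@@]1(OC(C)=O)C[C@H]2[C@H](C)C[C@@H](O[Si](C)(C)C(C)(C)C)C=C(C)C | intermediate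
13 | (1R,4S,5R)-4-[(2R,4R)-4-{[tert-butyl(dimethyl)silyl]oxy}-6-methylhept-5-en-2-yl]-5-hydroxy-1-methyl-2-oxocyclohexane-1-carbaldehyde | O[C@@H]1C[C@](C)(C=O)C(=O)C[C@H]1[C@H](C)C[C@@H](O[Si](C)(C)C(C)(C)C)C=C(C)C | intermediate (not isolated)
14 | (2S,4R,5S)-5-[(2R,4R)-4-{[tert-butyl(dimethyl)silyl]oxy}-6-methylhept-5-en-2-yl]-4-hydroxy-2-methylcyclohexan-1-one | O[C@@H]1C[C@H](C)C(=O)C[C@H]1[C@H](C)C[C@@H](O[Si](C)(C)C(C)(C)C)C=C(C)C | intermediate
15 | (2Z)-2-methylbut-2-enoic acid (angelic acid) | C/C=C(/C)C(=O)O | starting material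
16 | (1R,2S,5S)-2-[(2R,4R)-4-{[tert-butyl(dimethyl)silyl]oxy}-6-methylhept-5-en-2-yl]-5-methyl-4-oxocyclohexyl (2Z)-2-methylbut-2-enoate | C/C=C(/C)C(=O)O[C@@H]1C[C@H](C)C(=O)C[C@H]1[C@H](C)C[C@@H](O[Si](C)(C)C(C)(C)C)C=C(C)C | intermediate
17 | (1R,2S,4R,5S)-2-[(2R,4R)-4-{[tert-butyl(dimethyl)silyl]oxy}-6-methylhept-5-en-2-yl]-4-hydroxy-5-methylcyclohexyl (2Z)-2-methylbut-2-enoate | C/C=C(/C)C(=O)O[C@@H]1C[C@H](C)[C@H](O)C[C@H]1[C@H](C)C[C@@H](O[Si](C)(C)C(C)(C)C)C=C(C)C | intermediate
18 | (1R,2S,4R,5S)-4-hydroxy-2-[(2R,4R)-4-hydroxy-6-methylhept-5-en-2-yl]-5-methylcyclohexyl (2Z)-2-methylbut-2-enoate | C/C=C(/C)C(=O)O[C@@H]1C[C@H](C)[C@H](O)C[C@H]1[C@H](C)C[C@@H](O)C=C(C)C | intermediate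
19 | (1R,2S,4R,5S)-4-acetoxy-2-[(2R,4R)-4-acetoxy-6-methylhept-5-en-2-yl]-5-methylcyclohexyl (2Z)-2-methylbut-2-enoate | C/C=C(/C)C(=O)O[C@@H]1C[C@H](C)[C@H](OC(C)=O)C[C@H]1[C@H](C)C[C@H](C=C(C)C)OC(C)=O | target

## Step count and risks

Total steps: 14. Longest linear sequence: 14 steps (1 → 19).

Steps most likely to fail:

Step 8 (key cycloaddition). What may go wrong: slow formation of the congested C2–C1 bond next to a quaternary centre, Friedel–Crafts-type conjugate addition of furan C5 without ring closure, cycloreversion of the adduct, or loss of exo selectivity, which would erode the configuration of the carbinol carbon. Fallback, setting out from 9 and returning at 14: 9 is combined with the less hindered, two-point-binding dienophile 3-acryloyl-1,3-oxazolidin-2-one under the divalent copper bis(oxazoline) complex [Cu((R,R)-t-Bu-box)](SbF6)2 (t-Bu-box = 2,2'-propane-2,2-diylbis(4-tert-butyl-4,5-dihydrooxazole); ligand antipode chosen as in the remark) in CH2Cl2 at −78 °C. This is a Lewis-acid-catalysed Diels–Alder reaction with close precedent for furan and for 1-acetoxybutadiene, and should give, after removal of the exo isomer, the endo imide adduct F1. Diimide reduction as in step 9 gives the saturated imide F2. K2CO3 in MeOH cleaves the bridgehead acetate and the imide and opens the bridge to the β-keto ester F3. C-Methylation with MeI and K2CO3 in acetone gives the methylated keto ester F4. LiOH in aqueous THF, then acidification and gentle warming (hydrolysis, decarboxylation, equilibration of the α-centre) returns to 14. The methyl group is thus introduced after the cycloaddition instead of with the dienophile.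

Step 9 (diimide reduction). What may go wrong: cycloreversion of 11 or side reactions of its aldehyde before the hindered, trisubstituted strained alkene is saturated, or partial reduction of the side-chain alkene. Fallback, setting out from 11 and returning at 14: 11 is treated directly with K2CO3 in MeOH, which opens the bridge and removes the formyl group to give the hydroxy enone F5. Hydroxyl-directed hydrogenation with the monovalent rhodium complex [Rh(nbd)(dppb)]BF4 (nbd = norbornadiene, dppb = 1,4-bis(diphenylphosphino)butane) under H2 pressure in CH2Cl2 should then deliver hydrogen to the ring alkene from the face of the ring hydroxyl, placing the side chain trans to it; the side-chain alkene has no free hydroxyl and should be much slower. Brief equilibration with DBU gives 14. The stereocentre is then set by coordination to the hydroxyl instead of by the strain and shape of the bicycle.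

Step 2 (conjugate methylation). What may go wrong: competing 1,2-addition of the Grignard reagent and insufficient face selectivity on a β-heteroaryl, cross-conjugated dienone. Fallback, setting out from 2 and returning at 4: the kinetic enolate of 2 (LiN(i-Pr)2, THF, −78 °C) is added to acetaldehyde to give the aldol F6. Acid-catalysed dehydration (p-toluenesulfonic acid, cat.) gives the dienone F7. Rhodium-catalysed asymmetric 1,4-addition of furan-3-boronic acid (Hayashi–Miyaura reaction; Rh(acac)(C2H4)2, 2,2'-bis(diphenylphosphino)-1,1'-binaphthyl as whichever enantiomer delivers the (6R) product, dioxane/H2O, 100 °C) to the less substituted alkene of F7 gives 4. The stereocentre is then made by adding the furyl group to a methyl-bearing alkene instead of the methyl group to a furyl-bearing alkene.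

Further compounds
F1 | step 8 | (1S,2R,4R)-5-[(2R,4R)-4-{[tert-butyl(dimethyl)silyl]oxy}-6-methylhept-5-en-2-yl]-2-(2-oxo-1,3-oxazolidine-3-carbonyl)-7-oxabicyclo[2.2.1]hept-5-en-1-yl acetate (endo imide) | O1[C@@H]2C[C@@H](C(=O)N3CCOC3=O)[C@@]1(OC(C)=O)C=C2[C@H](C)C[C@@H](O[Si](C)(C)C(C)(C)C)C=C(C)C
F2 | step 8 | (1S,2R,4R,5S)-5-[(2R,4R)-4-{[tert-butyl(dimethyl)silyl]oxy}-6-methylhept-5-en-2-yl]-2-(2-oxo-1,3-oxazolidine-3-carbonyl)-7-oxabicyclo[2.2.1]heptan-1-yl acetate | O1[C@@H]2C[C@@H](C(=O)N3CCOC3=O)[C@@]1(OC(C)=O)C[C@H]2[C@H](C)C[C@@H](O[Si](C)(C)C(C)(C)C)C=C(C)C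
F3 | step 8 | methyl (4S,5R)-4-[(2R,4R)-4-{[tert-butyl(dimethyl)silyl]oxy}-6-methylhept-5-en-2-yl]-5-hydroxy-2-oxocyclohexane-1-carboxylate (C1 epimers and enol) | O[C@@H]1CC(C(=O)OC)C(=O)C[C@H]1[C@H](C)C[C@@H](O[Si](C)(C)C(C)(C)C)C=C(C)C
F4 | step 8 | methyl (4S,5R)-4-[(2R,4R)-4-{[tert-butyl(dimethyl)silyl]oxy}-6-methylhept-5-en-2-yl]-5-hydroxy-1-methyl-2-oxocyclohexane-1-carboxylate (C1 epimers) | O[C@@H]1CC(C)(C(=O)OC)C(=O)C[C@H]1[C@H](C)C[C@@H](O[Si](C)(C)C(C)(C)C)C=C(C)C
F5 | step 9 | (4R)-3-[(2R,4R)-4-{[tert-butyl(dimethyl)silyl]oxy}-6-methylhept-5-en-2-yl]-4-hydroxy-6-methylcyclohex-2-en-1-one (C6 epimers) | O[C@@H]1CC(C)C(=O)C=C1[C@H](C)C[C@@H](O[Si](C)(C)C(C)(C)C)C=C(C)C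
F6 | step 2 | 6-hydroxy-2-methylhept-2-en-4-one (racemic) | CC(O)CC(=O)C=C(C)C
F7 | step 2 | (2E)-6-methylhepta-2,5-dien-4-one | C/C=C/C(=O)C=C(C)C
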